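Choose between the two flasks below before charging either: I had to say whether cooling at 3.0 h cost enough to matter.

| flask | left-handed substrate | right-handed substrate | gas | temperature | remark | time |
|---|---|---|---|---|---|---|
| grey | 0.070 M | 0.070 M | 7 mM (held) | 25 °C | run made earlier |  |
| ochre | 0.11 M | 0.11 M | 7 mM (held) | 50 °C | run made earlier |  |
| south-west | 0.050 M | 0.050 M | 7.0 mM (held) |  | at 70 °C until 3.0 h, from then on at 30 °C | 10 h |
| north-east | 0.050 M | 0.050 M | 7.0 mM (held) |  | at 70 °C throughout | 10 h |

| grey: time / h | grey: left-handed product / % | ochre: time / h | ochre: left-handed product / % |
|---|---|---|---|
| 10.0 | 3.2 | 2.50 | 5.3 |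
| 30.0 | 9.1 | 8.00 | 18.9 |
| 60.0 | 18.3 | 15.0 | 27.8 |
| 72.0 | 19.4 | 20.0 | 34.9 |
| 120 | 25.4 | 30.0 | 41.8 |

(standard deviation of a reading: 1 percentage point)

- partner is single-handed; left-handed substrate and right-handed substrate are mirror images of each other, charged as a racemate, each of them at the stated concentration
- at the start none of the gas is in solution
- the handed part of partner does not stay in what it makes, so the products of the two hands are mirror images too

- which one finishes higher in amount of left-handed product, in percent of the left-handed substrate and right-handed substrate together charged ("neither" within 2 percentage points) (south-west / north-east / neither)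
- amount of left-handed product at the end, in percent of the left-handed substrate and right-handed substrate together charged, south-west
- amount of left-handed product at the end, in percent of the left-handed substrate and right-handed substrate together charged, north-east

Each hand gives its own product, so left-handed product can reach 50.0 % of the total charge. I treated left-handed substrate as pseudo-first-order and integrated its rate. The exposure E is the time integral of the rate constant, equal to ln of c(left-handed substrate) as charged over c(left-handed substrate) now, and the product's distance from the ceiling falls as e^−E.

The last grey reading gave 0.00591 /h and the last ochre reading 0.0603 /h, so an activation energy of 74.4 kJ/mol, though the two runs also differ in charge. That extrapolated to 0.00970 /h at 30 °C and 0.303 /h at 70 °C, the hot exposure rate, meaning exposure gained per hour of heat.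

North-east therefore collects 3.03, which is 47.6 %. South-west collects 0.976, which is 31.2 %. The gap of 16 percentage points far exceeds the margin of 2 points, so I chose not to cool. One warning stood in the ochre run: its first reading, 5.3 % at 2.50 h, lay 1.7 points under this rate, with a scatter of 1 point, and these flasks start with no gas in solution.

The forecast also chose north-east, with 29 % for south-west and 45 % for north-east, somewhat below my figures, saying “then north-east runs much faster”.

North-east gave 45.1 % and south-west 21.7 %, so the choice stood, but south-west fell 9.5 points short of my figure.

    gas ⇌ partner, rate k1*(csat - [partner]) (kL = 3.00 /h)
    partner → decomposition product (k = 1.90 × 10⁻⁴ /h, Ea = 124 kJ/mol)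
    partner ⇌ dormant form (K = 6.90, k = 1.60 /h, Ea = 105 kJ/mol, ΔH = −9.00 kJ/mol)
    partner + right-handed substrate → right-handed product (k = 39.0 /M/h, Ea = 73.0 kJ/mol)
    partner + left-handed substrate → left-handed product (k = 70.0 /M/h, Ea = 79.0 kJ/mol)
    (constants at 70 °C)

South-west had reached an exposure of 0.487 by 3.00 h against my 0.909, a deficit of 0.421, with partner at 0.00275 M against the gas saturation of 7.0 mM. In south-west at 70 °C, partner's half-life by the step with left-handed substrate alone, the concentrations as charged, is 0.20 h, shorter than the 0.231 h in which the gas feed alone closes half the gap to saturation. North-east had the same charge and temperature as south-west up to 3.0 h, so for north-east read at 4.0 h I took over that deficit: the hot rate less the deficit gives exposure 0.790, so 27.3 % left-handed product; the computed flask holds 24.9 %.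

The runs come from a simulation from invented constants; scatter was added.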